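**Retrosynthetic overview**
1. Target ⇐ 17-nor-16-ketone (CH2 put on last) ⇐ 2-ene (β-face osmylation gives the 2β,3β-diol) ⇐ 3-ketone of the closed ring A.
2. Ring A and the 19,10-lactone ⇐ tricyclic enone ester 26 by carbonyl allylation at C10, O-propanoylation, intramolecular Michael addition (C4–C5, γ-lactone) and intramolecular aldol (C3–C4).
3. 26 ⇐ bicyclo[3.2.1]octane tricycle by C6 enol-triflate carbonylation (C7), epoxide-to-11-ketone rearrangement and C10 allylic oxidation; ring D ⇐ palladium cycloalkenylation of a silyl dienol ether onto an angular allyl group.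
4. Key C–C bond: C8–C14, by intermolecular Michael addition of 2-allylcyclopentane-1,3-dione (ring B fragment plus C15, C16) to methyl vinyl ketone (ring C fragment, C11–C14); the L-proline aldol that follows fixes C8.
5. Ring order: B (from the dione) → C → D → γ-lactone → A. Gibberellane atom numbers are used for all intermediates; β is the face of C15 at C8.

Assumption: the SMILES is read as the natural-series gibberellin 2β,3β,11β-trihydroxy-GA9 (19,10-lactone, 7-oic acid).

**Route**

Step 1
Reactants: 1 cyclopentane-1,3-dione; 2 allyl methyl carbonate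
Product: 3 2-allylcyclopentane-1,3-dione
Conditions: Pd(PPh3)4 (1 mol %), THF, 25 °C
Reagents that add atoms: none
Why: Tsuji–Trost allylation in which zerovalent palladium ionises the carbonate, the released methoxide deprotonates the acidic dione and the soft enolate is C-allylated at the future C8 (no stereocentre).

Step 2
Reactants: 3 2-allylcyclopentane-1,3-dione; 4 methyl vinyl ketone
Product: 5 2-allyl-2-(3-oxobutyl)cyclopentane-1,3-dione
Conditions: H2O, AcOH (cat.), 70 °C
Reagents that add atoms: none
Why: Michael addition of the 2-substituted 1,3-dione (through its enol) to the enone forms the fragment-joining C8–C14 bond and the quaternary, still prochiral, C8.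

Step 3
Reactants: 5 triketone
Product: 7 (R)-7a-allyl-2,3,7,7a-tetrahydro-1H-indene-1,5(6H)-dione, via ketol 6 (not isolated)
Conditions: L-proline (30 mol %), DMF, 20 °C, 72 h; then H2SO4 (cat.), 95 °C
Reagents that add atoms: none
Why: Hajos–Parrish (Eder–Sauer–Wiechert) aldol in which the proline enamine of the side-chain ketone (C11) attacks one of the two enantiotopic ring carbonyls (C9), fixing C8 in the same spatial sense as the (S)-methyl series (descriptor R because allyl outranks C14), and acid then dehydrates the ketol to the enone.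

Step 4
Reactants: 7 enedione
Product: 8 (1S,7aR)-7a-allyl-1-hydroxy-1,2,3,6,7,7a-hexahydro-5H-inden-5-one
Conditions: NaBH4 (0.3 equiv), EtOH, −20 °C
Reagents that add atoms: none
Why: Chemoselective hydride reduction of the saturated cyclopentanone beside the less electrophilic enone, hydride arriving anti to the angular allyl group (6β-alcohol, a temporary mask for the C6 ketone; crystallisation here raises the ee).

Step 5
Reactants: 8 hydroxy enone
Product: 9 bis-silyl dienol ether
Conditions: LiN(iPr)2 (2.3 equiv), THF, −78 °C; tBuMe2SiCl (2.5 equiv), DMPU, −78 → 0 °C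
Reagents that add atoms: tert-butyldimethylsilyl chloride, CC(C)(C)[Si](C)(C)Cl
Why: Kinetic deprotonation of the enone at the α′ carbon C13 gives the cross-conjugated dienolate, and O-silylation traps both it and the lithium alkoxide (regiodefined enol ether, no new stereocentre).

Step 6
Reactants: 9 bis-silyl dienol ether
Product: 10 tricyclic 16-methylene-9(11)-en-12-one
Conditions: Pd(OAc)2 (10 mol %), O2 (1 atm), DMSO, 45 °C
Reagents that add atoms: none
Why: Palladium-promoted cycloalkenylation of a silyl enol ether (divalent palladium activates the allyl alkene, C13 attacks C16 in a 5-exo mode, β-hydride elimination gives the exocyclic methylene, O2 reoxidises the metal); the two-carbon bridge can only span C8 and C13 on one face, which sets C13.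

Step 7
Reactants: 10 tricyclic methylene enone
Product: 12 17-nor-9(11)-ene-12,16-dione, via ozonide 11 (not isolated)
Conditions: O3, CH2Cl2, pyridine (trace), −78 °C; then Me2S, −78 → 20 °C
Reagents that add atoms: ozone, [O-][O+]=O
Why: Ozonolysis, in which the electron-rich 1,1-disubstituted alkene reacts far faster than the conjugated enone C=C, unmasks the C16 ketone that carries the methylene again only at the end.

Step 8
Reactants: 12 ene-dione
Product: 13 16,16-ethylenedioxy-9(11)-en-12-one
Conditions: ethylene glycol, pyridinium p-toluenesulfonate (cat.), benzene, reflux (Dean–Stark)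
Reagents that add atoms: ethylene glycol, OCCO
Why: Acid-catalysed ketalisation is selective for the saturated five-ring ketone over the conjugated, less electrophilic C12 carbonyl.

Step 9
Reactants: 13 ketal enone
Product: 14 12β-allylic alcohol
Conditions: NaBH4, CeCl3·7H2O, MeOH, 0 °C
Reagents that add atoms: none
Why: Luche 1,2-reduction of the enone, hydride coming from the α face away from the ketal-bearing two-carbon bridge (the C12 centre is removed in step 11, so its configuration is immaterial).

Step 10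
Reactants: 14 allylic alcohol
Product: 15 12β-acetate
Conditions: Ac2O, pyridine, 4-(dimethylamino)pyridine (cat.), CH2Cl2, 20 °C
Reagents that add atoms: acetic anhydride, CC(=O)OC(C)=O
Why: Nucleophile-catalysed acylation turns the allylic hydroxyl into a leaving group for reductive cleavage.

Step 11
Reactants: 15 allylic acetate
Product: 16 16,16-ethylenedioxy-9(11)-ene
Conditions: Li, NH3 (l), THF, −78 °C, 10 min; NH4Cl
Reagents that add atoms: none
Why: Dissolving-metal (Birch-type) cleavage of the allylic C–O bond, the allyl anion being protonated at the less substituted C12 to leave the more substituted 9(11)-alkene and remove the oxygen that was needed only for ring D closure.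

Step 12
Reactants: 16 silyl ether
Product: 17 9(11)-en-6β-ol
Conditions: Bu4NF, THF, 40 °C; NH4Cl (aq.)
Reagents that add atoms: none
Why: Fluoride-driven desilylation (strong Si–F bond) frees the C6 alcohol without touching the ketal.

Step 13
Reactants: 17 alcohol
Product: 18 9(11)-en-6-one
Conditions: Dess–Martin periodinane, NaHCO3, CH2Cl2, 20 °C
Reagents that add atoms: none
Why: Mild, buffered hypervalent-iodine oxidation returns the C6 ketone, now the only carbonyl in the molecule.

Step 14
Reactants: 18 ketone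
Product: 19 5,9(11)-dien-6-yl triflate
Conditions: KN(SiMe3)2 (1.1 equiv), THF, −78 °C; PhNTf2
Reagents that add atoms: N-phenylbis(trifluoromethanesulfonimide), O=S(=O)(N(c1ccccc1)S(=O)(=O)C(F)(F)F)C(F)(F)F
Why: Enolate O-sulfonylation is regiospecific because C8 is quaternary, so only C5 can be deprotonated.

Step 15
Reactants: 19 enol triflate; 20 carbon monoxide
Product: 21 2-(trimethylsilyl)ethyl 5,9(11)-diene-7-oate
Conditions: Pd(OAc)2 (5 mol %), PPh3 (10 mol %), Et3N, Me3SiCH2CH2OH, DMF, CO (1 atm), 60 °C
Reagents that add atoms: 2-(trimethylsilyl)ethanol, C[Si](C)(C)CCO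
Why: Palladium-catalysed alkoxycarbonylation (oxidative addition of zerovalent palladium to the vinyl triflate, CO insertion, alcoholysis) installs C7 as a fluoride-cleavable ester and leaves the 5-ene as the later Michael acceptor.

Step 16
Reactants: 21 diene ester
Product: 22 9α,11α-epoxide
Conditions: mCPBA, NaHCO3, CH2Cl2, 0 °C
Reagents that add atoms: 3-chloroperbenzoic acid, OOC(=O)c1cccc(Cl)c1
Why: Prilezhaev epoxidation occurs only at the electron-rich trisubstituted 9(11)-alkene (not the conjugated ester alkene) and from the exo α face, syn to the one-carbon bridge C14 and anti to the C15–C16 bridge.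

Step 17
Reactants: 22 epoxide
Product: 23 11-oxo-5-ene ester (9β-H)
Conditions: BF3·OEt2 (0.3 equiv), CH2Cl2, −78 → −40 °C; Et3N
Reagents that add atoms: none
Why: Meinwald rearrangement in which the Lewis acid opens the epoxide at tertiary C9 and the 11β-hydrogen migrates to C9 on the face opposite the departing α-oxygen, giving the 11-ketone with 9β-H, which should also be the more stable cis B/C fusion.

Step 18
Reactants: 23 11-ketone
Product: 24 11β-alcohol
Conditions: NaBH4, MeOH/THF, −20 °C
Reagents that add atoms: none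
Why: Hydride reduction from the exo α face, because the β face is blocked by the axial C15–C16 bridge and its ketal, gives the endo (axial) 11β-alcohol and leaves the conjugated ester alone.

Step 19
Reactants: 24 11β-alcohol
Product: 25 11β-triethylsilyl ether
Conditions: Et3SiOTf, 2,6-lutidine, CH2Cl2, −40 → 0 °C
Reagents that add atoms: triethylsilyl trifluoromethanesulfonate, CC[Si](CC)(CC)OS(=O)(=O)C(F)(F)F
Why: Silyl triflate silylation copes with the hindered endo alcohol and gives an ether that survives the basic steps but falls to dilute acid.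

Step 20
Reactants: 25 silyl ether
Product: 26 10-oxo-5-ene ester (enone ester)
Conditions: Rh2(C6H10NO)4 (dirhodium tetracaprolactamate, 1 mol %), tBuOOH (70 % aq., 5 equiv), K2CO3, CH2Cl2, 20 °C
Reagents that add atoms: tert-butyl hydroperoxide, CC(C)(C)OO
Why: Radical allylic C–H oxidation (tert-butylperoxyl chain) at C10, the only allylic methylene of the unsaturated ester since C8 is quaternary, gives the enone; the adjacent C9 keeps the favoured cis ring fusion.

Step 21
Reactants: 26 enone ester; 27 allylmagnesium bromide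
Product: 28 10β-allyl-10α-hydroxy-5-ene ester
Conditions: THF, −78 °C; NH4Cl (aq.)
Reagents that add atoms: none
Why: Carbonyl allylation (allyl Grignard 1,2-addition, faster at the ketone than at the hindered ester) from the β face of C10, syn to H9 and anti to the C9–C11 bond of ring C, gives the 10α-alkoxide that becomes the lactone oxygen.

Step 22
Reactants: 28 tertiary alcohol; 29 propanoyl chloride
Product: 30 10α-propanoate
Conditions: LiN(SiMe3)2, THF, −78 °C; then 29, −78 → 0 °C
Reagents that add atoms: none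
Why: O-acylation of the tertiary alkoxide, using lithium rather than potassium as counter-ion so that the 1,5-dien-3-olate does not undergo anionic oxy-Cope rearrangement.

Step 23
Reactants: 30 propanoate
Product: 31 19,10-γ-lactone (ring A still open)
Conditions: LiN(iPr)2 (1.2 equiv), THF, −78 → −30 °C; AcOH
Reagents that add atoms: none
Why: Intramolecular Michael addition (5-exo-trig) of the propanoate enolate to C5 of the unsaturated ester, where the γ-lactone must be cis-fused to ring B so that C4 bonds to the α face of C5 (5β-H); C4 and C6 form as mixtures that converge in step 26.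

Step 24
Reactants: 31 allyl lactone
Product: 33 primary alcohol (3-hydroxypropyl lactone), via alkylborane 32 (not isolated)
Conditions: 9-BBN, THF, 0 → 20 °C; then H2O2 (30 %), NaOAc (aq.), 20 °C
Reagents that add atoms: hydrogen peroxide, OO
Why: Anti-Markovnikov hydroboration–oxidation of the only alkene places oxygen on C3, and 9-BBN leaves the esters, lactone and ketal alone.

Step 25
Reactants: 33 primary alcohol
Product: 34 C3 aldehyde
Conditions: Dess–Martin periodinane, NaHCO3, CH2Cl2, 20 °C
Reagents that add atoms: none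
Why: Buffered hypervalent-iodine oxidation stops cleanly at the aldehyde.

Step 26
Reactants: 34 aldehyde
Product: 35 3-hydroxy-19,10-lactone with ring A closed
Conditions: KOtBu (0.3 equiv), tBuOH/THF, 0 °C; NH4Cl
Reagents that add atoms: none
Why: Intramolecular aldol under reversible conditions (the reverse of the known retro-aldol of 3-hydroxy gibberellin lactones), in which the bridged ring can only close with C3 on the side of C1, so the C4 methyl is β, while C6 equilibrates to the more stable 6β-ester trans to C4; both C3 epimers are carried on.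

Step 27
Reactants: 35 aldol
Product: 36 3-oxo-19,10-lactone
Conditions: Dess–Martin periodinane, NaHCO3, CH2Cl2, 20 °C
Reagents that add atoms: none
Why: Oxidation merges the C3 epimers into one β-keto lactone that cannot enolise towards the quaternary C4.

Step 28
Reactants: 36 3-ketone
Product: 37 2-en-3-yl triflate
Conditions: KN(SiMe3)2 (1.05 equiv), THF, −78 °C; PhNTf2
Reagents that add atoms: N-phenylbis(trifluoromethanesulfonimide), O=S(=O)(N(c1ccccc1)S(=O)(=O)C(F)(F)F)C(F)(F)F
Why: Enol triflate formation is regiospecific towards C2, the only enolisable side of the ketone, which is more acidic than the hindered C6 ester position.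

Step 29
Reactants: 37 enol triflate
Product: 38 2-ene 19,10-lactone
Conditions: Pd(OAc)2 (5 mol %), PPh3 (10 mol %), Bu3N, HCO2H, DMF, 60 °C
Reagents that add atoms: none
Why: Palladium-catalysed formate reduction of the vinyl triflate (oxidative addition to zerovalent palladium, formate decarboxylation, reductive elimination of C–H) gives the 2-ene without touching other groups.

Step 30
Reactants: 38 2-ene
Product: 39 2β,3β-diol
Conditions: OsO4 (2 mol %), N-methylmorpholine N-oxide, acetone/H2O, 20 °C
Reagents that add atoms: N-methylmorpholine N-oxide, C[N+]1([O-])CCOCC1; water, O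
Why: Upjohn syn-dihydroxylation from the β (exo) face, because the α face is covered by the 19,10-lactone bridge, sets C2 and C3 together as the 2β,3β-diol.

Step 31
Reactants: 39 protected diol
Product: 40 17-nor-16-oxo triol ester
Conditions: 1 M HCl, THF, 30 °C
Reagents that add atoms: water, O
Why: Acid hydrolysis removes the dioxolane and the triethylsilyl ether in one operation at a stage that has no acid-sensitive alkene.

Step 32
Reactants: 40 norketone; 41 dibromomethane
Product: 42 2-(trimethylsilyl)ethyl ester of the target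
Conditions: Zn, TiCl4, THF/CH2Cl2, 0 → 20 °C
Reagents that add atoms: none
Why: Lombardo–Takai methylenation, a non-basic zinc–titanium carbenoid, converts the ketone to the 16-methylene without retro-aldol at C3 and without attacking ester or lactone.

Step 33
Reactants: 42 ester
Product: 43 target acid
Conditions: Bu4NF, THF, 0 → 20 °C; then AcOH
Reagents that add atoms: none
Why: Fluoride-induced β-elimination of the 2-(trimethylsilyl)ethyl ester frees the C7 acid under conditions too mild and brief for lactone opening or C3 epimerisation.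

**Compound list**
1 | cyclopentane-1,3-dione | O=C1CCC(=O)C1 | starting material
2 | allyl methyl carbonate | C=CCOC(=O)OC | starting material
3 | 2-allylcyclopentane-1,3-dione | C=CCC1C(=O)CCC1=O | intermediate
4 | methyl vinyl ketone (but-3-en-2-one) | CC(=O)C=C | starting material
5 | 2-allyl-2-(3-oxobutyl)cyclopentane-1,3-dione | C=CCC1(CCC(C)=O)C(=O)CCC1=O | intermediate
6 | cis-fused ketol, 7a-allyl-3a-hydroxy-hexahydroindane-1,5-dione (OH cis to allyl) | C=CC[C@]12CCC(=O)C[C@@]1(O)CCC2=O | intermediate
7 | (R)-7a-allyl-2,3,7,7a-tetrahydro-1H-indene-1,5(6H)-dione | C=CC[C@]12CCC(=O)C=C1CCC2=O | intermediate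
8 | (1S,7aR)-7a-allyl-1-hydroxy-1,2,3,6,7,7a-hexahydro-5H-inden-5-one (6β-OH, cis to allyl) | C=CC[C@]12CCC(=O)C=C1CC[C@@H]2O | intermediate
9 | 6β-OTBS ether of the 12-(tert-butyldimethylsilyloxy)-9(11),12-diene | C=CC[C@]12CC=C(O[Si](C)(C)C(C)(C)C)C=C1CC[C@@H]2O[Si](C)(C)C(C)(C)C | intermediate
10 | tricycle (rings B, C, D): 6β-OTBS-16-methylene-9(11)-en-12-one, C15–C16 bridge from C8 to C13 | C=C1C[C@]23C[C@H]1C(=O)C=C2CC[C@@H]3O[Si](C)(C)C(C)(C)C | intermediate
11 | ozonide of 10 (spiro-1,2,4-trioxolane at C16, epimers) | C1OOC2(O1)C[C@]34C[C@H]2C(=O)C=C3CC[C@@H]4O[Si](C)(C)C(C)(C)C | intermediate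
12 | 17-nor-6β-OTBS-9(11)-ene-12,16-dione | O=C1C[C@]23C[C@H]1C(=O)C=C2CC[C@@H]3O[Si](C)(C)C(C)(C)C | intermediate
13 | 16,16-ethylenedioxy-6β-OTBS-9(11)-en-12-one | O1CCOC12C[C@]34C[C@H]2C(=O)C=C3CC[C@@H]4O[Si](C)(C)C(C)(C)C | intermediate
14 | 16,16-ethylenedioxy-6β-OTBS-9(11)-en-12β-ol | O1CCOC12C[C@]34C[C@H]2[C@H](O)C=C3CC[C@@H]4O[Si](C)(C)C(C)(C)C | intermediate
15 | 12β-acetate of 14 | O1CCOC12C[C@]34C[C@H]2[C@H](OC(C)=O)C=C3CC[C@@H]4O[Si](C)(C)C(C)(C)C | intermediate
16 | 16,16-ethylenedioxy-6β-OTBS-9(11)-ene | O1CCOC12C[C@]34C[C@H]2CC=C3CC[C@@H]4O[Si](C)(C)C(C)(C)C | intermediate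
17 | 16,16-ethylenedioxy-9(11)-en-6β-ol | O1CCOC12C[C@]34C[C@H]2CC=C3CC[C@@H]4O | intermediate
18 | 16,16-ethylenedioxy-9(11)-en-6-one | O1CCOC12C[C@]34C[C@H]2CC=C3CCC4=O | intermediate
19 | 16,16-ethylenedioxy-5,9(11)-dien-6-yl triflate | O1CCOC12C[C@]34C[C@H]2CC=C3CC=C4OS(=O)(=O)C(F)(F)F | intermediate
20 | carbon monoxide | [C-]#[O+] | starting material
21 | 2-(trimethylsilyl)ethyl 16,16-ethylenedioxy-5,9(11)-diene-7-oate | O1CCOC12C[C@]34C[C@H]2CC=C3CC=C4C(=O)OCC[Si](C)(C)C | intermediate
22 | 9α,11α-epoxide of 21 | O1CCOC12C[C@]34C[C@H]2C[C@H]5O[C@]53CC=C4C(=O)OCC[Si](C)(C)C | intermediate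
23 | 11-oxo-5-ene ester, 9β-H | O1CCOC12C[C@]34C[C@H]2CC(=O)[C@H]3CC=C4C(=O)OCC[Si](C)(C)C | intermediate
24 | 11β-hydroxy-5-ene ester | O1CCOC12C[C@]34C[C@H]2C[C@H](O)[C@H]3CC=C4C(=O)OCC[Si](C)(C)C | intermediate
25 | 11β-triethylsilyloxy-5-ene ester | O1CCOC12C[C@]34C[C@H]2C[C@H](O[Si](CC)(CC)CC)[C@H]3CC=C4C(=O)OCC[Si](C)(C)C | intermediate
26 | 11β-triethylsilyloxy-10-oxo-5-ene ester (tricyclic enone ester) | O1CCOC12C[C@]34C[C@H]2C[C@H](O[Si](CC)(CC)CC)[C@H]3C(=O)C=C4C(=O)OCC[Si](C)(C)C | intermediate
27 | allylmagnesium bromide | C=CC[Mg]Br | starting material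
28 | 10β-allyl-10α-hydroxy-5-ene ester | O1CCOC12C[C@]34C[C@H]2C[C@H](O[Si](CC)(CC)CC)[C@H]3[C@](O)(CC=C)C=C4C(=O)OCC[Si](C)(C)C | intermediate
29 | propanoyl chloride | CCC(=O)Cl | starting material
30 | 10α-propanoate of 28 | O1CCOC12C[C@]34C[C@H]2C[C@H](O[Si](CC)(CC)CC)[C@H]3[C@](OC(=O)CC)(CC=C)C=C4C(=O)OCC[Si](C)(C)C | intermediate
31 | 10β-allyl-19,10-γ-lactone, 5β-H (C4 and C6 epimers) | O1CCOC12C[C@]34C[C@H]2C[C@H](O[Si](CC)(CC)CC)[C@H]3[C@@]5(CC=C)OC(=O)C(C)[C@H]5C4C(=O)OCC[Si](C)(C)C | intermediate
32 | B-alkyl-9-BBN adduct of 31 (boron on C3) | O1CCOC12C[C@]34C[C@H]2C[C@H](O[Si](CC)(CC)CC)[C@H]3[C@@]5(CCCB6C7CCCC6CCC7)OC(=O)C(C)[C@H]5C4C(=O)OCC[Si](C)(C)C | intermediate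
33 | 10β-(3-hydroxypropyl) lactone | O1CCOC12C[C@]34C[C@H]2C[C@H](O[Si](CC)(CC)CC)[C@H]3[C@@]5(CCCO)OC(=O)C(C)[C@H]5C4C(=O)OCC[Si](C)(C)C | intermediate
34 | 10β-(3-oxopropyl) lactone (C3 aldehyde) | O1CCOC12C[C@]34C[C@H]2C[C@H](O[Si](CC)(CC)CC)[C@H]3[C@@]5(CCC=O)OC(=O)C(C)[C@H]5C4C(=O)OCC[Si](C)(C)C | intermediate
35 | tetracyclic 3-hydroxy-19,10-lactone, 4β-Me, 6β-ester (C3 epimers) | O1CCOC12C[C@]34C[C@H]2C[C@H](O[Si](CC)(CC)CC)[C@H]3[C@@]56CCC(O)[C@@](C)(C(=O)O5)[C@H]6[C@@H]4C(=O)OCC[Si](C)(C)C | intermediate
36 | 3-oxo-19,10-lactone | O1CCOC12C[C@]34C[C@H]2C[C@H](O[Si](CC)(CC)CC)[C@H]3[C@@]56CCC(=O)[C@@](C)(C(=O)O5)[C@H]6[C@@H]4C(=O)OCC[Si](C)(C)C | intermediate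
37 | 2-en-3-yl triflate | O1CCOC12C[C@]34C[C@H]2C[C@H](O[Si](CC)(CC)CC)[C@H]3[C@@]56CC=C(OS(=O)(=O)C(F)(F)F)[C@@](C)(C(=O)O5)[C@H]6[C@@H]4C(=O)OCC[Si](C)(C)C | intermediate
38 | 2-ene 19,10-lactone (protected 17-nor-16-oxo-2,3-didehydro-11β-hydroxy-GA9 ester) | O1CCOC12C[C@]34C[C@H]2C[C@H](O[Si](CC)(CC)CC)[C@H]3[C@@]56CC=C[C@@](C)(C(=O)O5)[C@H]6[C@@H]4C(=O)OCC[Si](C)(C)C | intermediate
39 | 2β,3β-diol of 38 | O1CCOC12C[C@]34C[C@H]2C[C@H](O[Si](CC)(CC)CC)[C@H]3[C@@]56C[C@H](O)[C@H](O)[C@@](C)(C(=O)O5)[C@H]6[C@@H]4C(=O)OCC[Si](C)(C)C | intermediate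
40 | 2-(trimethylsilyl)ethyl 2β,3β,11β-trihydroxy-16-oxo-17-nor-GA9 ester | O=C1C[C@]23C[C@H]1C[C@H](O)[C@H]2[C@@]12C[C@H](O)[C@H](O)[C@@](C)(C(=O)O1)[C@H]2[C@@H]3C(=O)OCC[Si](C)(C)C | intermediate
41 | dibromomethane | BrCBr | starting material
42 | 2-(trimethylsilyl)ethyl ester of the target | C=C1C[C@]23C[C@H]1C[C@H](O)[C@H]2[C@@]12C[C@H](O)[C@H](O)[C@@](C)(C(=O)O1)[C@H]2[C@@H]3C(=O)OCC[Si](C)(C)C | intermediate
43 | CNP0322347.1, 2β,3β,11β-trihydroxy-GA9 | C=C1C[C@]23C[C@H]1C[C@H](O)[C@H]2[C@@]12C[C@H](O)[C@H](O)[C@@](C)(C(=O)O1)[C@H]2[C@@H]3C(=O)O | target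

**Totals**
Total step count: 33. Longest linear sequence: 33 steps (the route is fully linear from 1; 2, 4, 20, 27, 29 and 41 enter in single steps).

**Three steps most likely to fail, with fallbacks**

Step 6. The palladium cycloalkenylation may stall at the hindered quaternary centre or give endocyclic alkene isomers. The fallback sets out from 8: silylate the alcohol (tBuMe2SiCl, imidazole, DMF) to the mono-silyl ether F1, cleave the allyl alkene with O3 then Me2S to the aldehyde F2, and close ring D by an intramolecular aldol through the kinetic α′ boron dienolate at C13 (Bu2BOTf, iPr2NEt, CH2Cl2, −78 °C) to the 16-hydroxy tricyclic enone F3. Dess–Martin oxidation of F3 gives 12, where the route is rejoined.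

Step 17. The C9 cation may lose a proton from C10 or take a 1,2-alkyl shift from C8 instead of the hydride shift. The fallback sets out from 21: hydroborate the 9(11)-alkene from the α face (BH3·THF, 0 °C; then H2O2, NaOAc) to the 9-epi-11α-alcohol F4, oxidise it with Dess–Martin periodinane to the 9-epi-11-ketone F5, and equilibrate C9 with 1,8-diazabicyclo[5.4.0]undec-7-ene (toluene, 60 °C) to the cis-fused ketone 23, where the route is rejoined.

Step 20. C–H oxidation next to an electron-poor alkene can be slow or unselective. The fallback sets out from 25: Wohl–Ziegler bromination at C10 (N-bromosuccinimide, azobisisobutyronitrile, PhCF3, 80 °C) gives the C10 allylic bromide F6, and Kornblum oxidation (AgBF4, DMSO, 20 °C; then Et3N) converts it to 26, where the route is rejoined.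

**Further compounds**
F1 | step 6 | (1S,7aR)-7a-allyl-1-(tert-butyldimethylsilyloxy)-1,2,3,6,7,7a-hexahydro-5H-inden-5-one | C=CC[C@]12CCC(=O)C=C1CC[C@@H]2O[Si](C)(C)C(C)(C)C
F2 | step 6 | angular acetaldehyde (C16 aldehyde) from ozonolysis of F1 | O=CC[C@]12CCC(=O)C=C1CC[C@@H]2O[Si](C)(C)C(C)(C)C
F3 | step 6 | 17-nor-16-hydroxy-6β-OTBS-9(11)-en-12-one (C16 epimers) | OC1C[C@]23C[C@H]1C(=O)C=C2CC[C@@H]3O[Si](C)(C)C(C)(C)C
F4 | step 17 | 9-epi-11α-hydroxy-5-ene ester (9α-H) | O1CCOC12C[C@]34C[C@H]2C[C@@H](O)[C@@H]3CC=C4C(=O)OCC[Si](C)(C)C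
F5 | step 17 | 9-epi-11-oxo-5-ene ester (9α-H) | O1CCOC12C[C@]34C[C@H]2CC(=O)[C@@H]3CC=C4C(=O)OCC[Si](C)(C)C
F6 | step 20 | 10-bromo-11β-triethylsilyloxy-5-ene ester (C10 epimers) | O1CCOC12C[C@]34C[C@H]2C[C@H](O[Si](CC)(CC)CC)[C@H]3C(Br)C=C4C(=O)OCC[Si](C)(C)C
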